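**Retrosynthetic overview**
1. The strategy rests on ring A of the flavonol (C4a, C5, C6, C7, C8, C8a): oxygens para to each other at C5 and C8, a third oxygen at C7 beside C8, and hydrogen at C6. This is the pattern a 3-alkoxy-4-hydroxycyclobut-2-enone delivers when it is annulated onto the C4a–C8a double bond of a 4-pyranone.
2. Endgame: the C7 isopropyl ether and the two benzyl ethers (C3–O, C3'–O) are cleaved, and C8–OH of a 5,8-quinol is methylated. The quinol arises from the C4a–C5 disconnection, a thermal cyclobutenone ring opening followed by six-electron electrocyclization (Moore cyclization).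
3. The cyclobutenone is cut at the bond between its carbinol carbon and the pyranone into a pyranon-2-yl magnesium reagent (from the iodide, made by Lewis-acid-free zincation and iodolysis) and isopropyl semisquarate (from diisopropyl squarate).
4. Ring C, with its C3 oxygen and ring B attached, comes from an aryl furyl carbinol (2-furyllithium plus the benzylated aldehyde) by Achmatowicz rearrangement, enone epoxidation and acid isomerisation.
5. Ring order: ring B is bought, ring C is formed in steps 3–6, ring A is formed last in step 11.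

Key step: step 11

Remark on the chemistry: the target is achiral; every chiral intermediate is racemic or a diastereomer mixture and loses all its stereocentres on the way, so no stereocontrol is needed. TMPZnCl·LiCl and iPrMgCl·LiCl are taken as commercial THF solutions.

**Route**

Step 1
Reactants: 1 3-hydroxy-4,5-dimethoxybenzaldehyde
Product: 2 3-(benzyloxy)-4,5-dimethoxybenzaldehyde
Conditions: BnBr, K2CO3, DMF, 25 °C
Reagents that add atoms: benzyl bromide, BrCc1ccccc1
Why: Williamson ether synthesis, in which the phenoxide is alkylated at oxygen by the benzylic bromide and the aldehyde is left untouched.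

Step 2
Reactants: 3 furan; 2 3-(benzyloxy)-4,5-dimethoxybenzaldehyde
Product: 5 [3-(benzyloxy)-4,5-dimethoxyphenyl](furan-2-yl)methanol (racemic), via 2-furyllithium 4 (not isolated)
Conditions: n-BuLi, THF, −78 → 0 °C; then 2, −78 °C; then H2O
Reagents that add atoms: none
Why: α-Lithiation of furan followed by 1,2-addition of the heteroaryllithium to the aldehyde; the carbinol centre forms racemic and needs no control because it becomes sp2 in step 6.

Step 3
Reactants: 5 [3-(benzyloxy)-4,5-dimethoxyphenyl](furan-2-yl)methanol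
Product: 6 2-[3-(benzyloxy)-4,5-dimethoxyphenyl]-6-hydroxy-2H-pyran-3(6H)-one (racemic, mixture of C6 epimers)
Conditions: NBS, NaHCO3, THF/H2O 4:1, 0 °C
Reagents that add atoms: water, O
Why: Achmatowicz rearrangement, in which bromonium-induced oxidative opening of the furan gives a Z-enedione that the carbinol hydroxyl closes to the pyranone lactol; the buffer protects the acid-labile carbinol and the furan should react far faster than the alkoxyarene.

Step 4
Reactants: 6 2-[3-(benzyloxy)-4,5-dimethoxyphenyl]-6-hydroxy-2H-pyran-3(6H)-one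
Product: 7 2-[3-(benzyloxy)-4,5-dimethoxyphenyl]-6-methoxy-2H-pyran-3(6H)-one (racemic, mixture of diastereomers)
Conditions: HC(OMe)3, BF3·OEt2 (cat.), CH2Cl2, 0 °C
Reagents that add atoms: trimethyl orthoformate, COC(OC)OC
Why: Acid-catalysed acetalisation through the ring oxocarbenium ion, with the orthoformate as methanol source and water scavenger; it masks the lactol, which would open under the basic conditions of step 5.

Step 5
Reactants: 7 2-[3-(benzyloxy)-4,5-dimethoxyphenyl]-6-methoxy-2H-pyran-3(6H)-one
Product: 8 4-[3-(benzyloxy)-4,5-dimethoxyphenyl]-2-methoxy-3,7-dioxabicyclo[4.1.0]heptan-5-one (racemic, mixture of diastereomers)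
Conditions: 30% H2O2, NaOH (cat.), MeOH, 0 °C
Reagents that add atoms: hydrogen peroxide, OO
Why: Weitz–Scheffer nucleophilic epoxidation of the enone by hydroperoxide anion; the configuration of the new centres is irrelevant because all four stereocentres disappear in step 6.

Step 6
Reactants: 8 4-[3-(benzyloxy)-4,5-dimethoxyphenyl]-2-methoxy-3,7-dioxabicyclo[4.1.0]heptan-5-one
Product: 9 2-[3-(benzyloxy)-4,5-dimethoxyphenyl]-3-hydroxy-4H-pyran-4-one
Conditions: 2 M H2SO4, 1,4-dioxane, 90 °C
Reagents that add atoms: none
Why: Acid-induced isomerisation of the α,β-epoxy ketone to the α-diketone, then β-elimination of methanol and enolisation, the sequence used for the maltol type of 3-hydroxy-4-pyranone; the aryl benzyl ether should tolerate dilute aqueous acid.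

Step 7
Reactants: 9 2-[3-(benzyloxy)-4,5-dimethoxyphenyl]-3-hydroxy-4H-pyran-4-one
Product: 10 3-(benzyloxy)-2-[3-(benzyloxy)-4,5-dimethoxyphenyl]-4H-pyran-4-one
Conditions: BnBr, K2CO3, DMF, 60 °C
Reagents that add atoms: benzyl bromide, BrCc1ccccc1
Why: Williamson ether synthesis on the acidic enolic hydroxyl, as in the benzylation of maltol; it removes the only acidic proton before the metalation.

Step 8
Reactants: 10 3-(benzyloxy)-2-[3-(benzyloxy)-4,5-dimethoxyphenyl]-4H-pyran-4-one
Product: 12 5-(benzyloxy)-6-[3-(benzyloxy)-4,5-dimethoxyphenyl]-2-iodo-4H-pyran-4-one, via pyranon-2-ylzinc chloride 11 (not isolated)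
Conditions: TMPZnCl·LiCl, THF, 25 °C; then I2, 0 °C
Reagents that add atoms: iodine, II
Why: Deprotonative zincation with a hindered zinc amide followed by iodolysis; with no MgCl2 or BF3 bound to the carbonyl the base should take the most acidic ring hydrogen, at C6 of 10 on the carbon bonded to the ring oxygen (C2 in the numbering of 12), and the covalent C–Zn bond avoids the ring opening that an anion at C5 beside the carbonyl would undergo.

Step 9
Reactants: 13 3,4-di(propan-2-yloxy)cyclobut-3-ene-1,2-dione (diisopropyl squarate)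
Product: 15 3-(propan-2-yloxy)cyclobut-3-ene-1,2-dione, via 4-hydroxy-2,3-di(propan-2-yloxy)cyclobut-2-en-1-one 14 (not isolated)
Conditions: LiAlH(OtBu)3, THF, −78 °C; aq HCl; then conc. HCl (cat.), CH2Cl2, 25 °C
Reagents that add atoms: none
Why: Selective 1,2-hydride reduction of one squarate carbonyl, then acid-promoted loss of the allylic hydroxyl and hydrolysis of the resulting alkoxy-stabilised cation with release of propan-2-ol, the standard way to the semisquarate.

Step 10
Reactants: 12 5-(benzyloxy)-6-[3-(benzyloxy)-4,5-dimethoxyphenyl]-2-iodo-4H-pyran-4-one; 15 3-(propan-2-yloxy)cyclobut-3-ene-1,2-dione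
Product: 17 5-(benzyloxy)-6-[3-(benzyloxy)-4,5-dimethoxyphenyl]-2-[1-hydroxy-4-oxo-2-(propan-2-yloxy)cyclobut-2-en-1-yl]-4H-pyran-4-one (racemic), via pyranon-2-ylmagnesium chloride 16 (not isolated)
Conditions: iPrMgCl·LiCl, THF, −78 °C; then 15, −78 → −40 °C; aq NH4Cl
Reagents that add atoms: none
Why: Iodine–magnesium exchange at an electron-poor alkenyl iodide followed by Grignard 1,2-addition to a cyclobutenedione; the carbanion should attack the carbonyl of 15 that flanks the isopropoxy-bearing carbon, since the other carbonyl is deactivated as a vinylogous ester, which places isopropoxy beside the carbinol carbon and hydrogen beside the remaining carbonyl, and the racemic carbinol centre is destroyed in step 11.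

Step 11
Reactants: 17 5-(benzyloxy)-6-[3-(benzyloxy)-4,5-dimethoxyphenyl]-2-[1-hydroxy-4-oxo-2-(propan-2-yloxy)cyclobut-2-en-1-yl]-4H-pyran-4-one
Product: 20 3-(benzyloxy)-2-[3-(benzyloxy)-4,5-dimethoxyphenyl]-5,8-dihydroxy-7-(propan-2-yloxy)-4H-chromen-4-one, via dienylketene 18 (not isolated), via 4aH-chromene-4,5-dione tautomer 19 (not isolated)
Conditions: p-xylene (degassed), 130 °C, Ar
Reagents that add atoms: none
Why: Heat should break the bond between the carbinol carbon and the carbonyl carbon of the four-membered ring in a conrotatory four-electron electrocyclic opening, the donor hydroxyl turning outward and the pyranonyl group inward, to give the (Z)-dienylketene 18 with the ketene carbon next to pyranone C3. That carbon is the nucleophilic α-carbon of the vinylogous ester and should bond to the electrophilic ketene carbon in a thermally allowed disrotatory six-electron electrocyclization, which closes the six-membered carbocyclic ring A across the future C4a–C8a bond as dienone 19; enolisation (hydrogen from C4a to the C5 oxygen) then aromatises it. This is the Moore cyclization known for 4-aryl-, 4-heteroaryl- and 4-alkenyl-4-hydroxycyclobutenones, applied here to closure onto the double bond of a 4-pyranone. No stereocentre remains, because the carbinol centre of 17 and the transient C4a centre of 19 both become sp2. The regiochemistry needed (hydroxyls at C5 and C8, isopropoxy at C7, hydrogen at C6) is fixed by the constitution of 17 and by the fact that the pyranone carbon bearing the cyclobutenone has only one carbon neighbour to close on, the other neighbour being the ring oxygen. The torquoselectivity needed is secured by the donor character of the hydroxyl, which rotates outward and so also stays away from the ketene and suppresses lactonisation to a furanone.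

Step 12
Reactants: 20 3-(benzyloxy)-2-[3-(benzyloxy)-4,5-dimethoxyphenyl]-5,8-dihydroxy-7-(propan-2-yloxy)-4H-chromen-4-one
Product: 21 3-(benzyloxy)-2-[3-(benzyloxy)-4,5-dimethoxyphenyl]-5-hydroxy-8-methoxy-7-(propan-2-yloxy)-4H-chromen-4-one
Conditions: MeI, K2CO3, acetone (degassed), 25 °C, Ar
Reagents that add atoms: iodomethane, CI
Why: Williamson O-methylation that should take the C8 hydroxyl only, because the C5 hydroxyl is hydrogen-bonded to the C4 carbonyl and much less acidic and nucleophilic; air is excluded because the quinol anion is oxidisable.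

Step 13
Reactants: 21 3-(benzyloxy)-2-[3-(benzyloxy)-4,5-dimethoxyphenyl]-5-hydroxy-8-methoxy-7-(propan-2-yloxy)-4H-chromen-4-one
Product: 22 3,5,7-trihydroxy-2-(3-hydroxy-4,5-dimethoxyphenyl)-8-methoxy-4H-chromen-4-one (CNP0225742.0)
Conditions: BCl3, C6HMe5, CH2Cl2, −78 → 0 °C; then H2O
Reagents that add atoms: none
Why: Lewis-acid dealkylation of aryl ethers, in which BCl3 with pentamethylbenzene as benzyl-cation scavenger should cleave both benzyl ethers at −78 °C and the secondary isopropyl ether on warming, while the three methyl ethers, none of them peri to the carbonyl, should survive the short exposure.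

**Compound list**
1 | 3-hydroxy-4,5-dimethoxybenzaldehyde | COc1cc(C=O)cc(O)c1OC | starting material
2 | 3-(benzyloxy)-4,5-dimethoxybenzaldehyde | COc1cc(C=O)cc(OCc2ccccc2)c1OC | intermediate
3 | furan | c1ccoc1 | starting material
4 | furan-2-yllithium (not isolated) | [Li]c1ccco1 | intermediate
5 | [3-(benzyloxy)-4,5-dimethoxyphenyl](furan-2-yl)methanol (racemic, one enantiomer drawn) | COc1cc([C@@H](O)c2ccco2)cc(OCc2ccccc2)c1OC | intermediate
6 | 2-[3-(benzyloxy)-4,5-dimethoxyphenyl]-6-hydroxy-2H-pyran-3(6H)-one (racemic, mixture of C6 epimers, configuration not specified) | COc1cc(C2OC(O)C=CC2=O)cc(OCc2ccccc2)c1OC | intermediate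
7 | 2-[3-(benzyloxy)-4,5-dimethoxyphenyl]-6-methoxy-2H-pyran-3(6H)-one (racemic, mixture of diastereomers, configuration not specified) | COc1cc(C2OC(OC)C=CC2=O)cc(OCc2ccccc2)c1OC | intermediate
8 | 4-[3-(benzyloxy)-4,5-dimethoxyphenyl]-2-methoxy-3,7-dioxabicyclo[4.1.0]heptan-5-one (racemic, mixture of diastereomers, configuration not specified) | COc1cc(C2OC(OC)C3OC3C2=O)cc(OCc2ccccc2)c1OC | intermediate
9 | 2-[3-(benzyloxy)-4,5-dimethoxyphenyl]-3-hydroxy-4H-pyran-4-one | COc1cc(-c2occc(=O)c2O)cc(OCc2ccccc2)c1OC | intermediate
10 | 3-(benzyloxy)-2-[3-(benzyloxy)-4,5-dimethoxyphenyl]-4H-pyran-4-one | COc1cc(-c2occc(=O)c2OCc2ccccc2)cc(OCc2ccccc2)c1OC | intermediate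
11 | [5-(benzyloxy)-6-[3-(benzyloxy)-4,5-dimethoxyphenyl]-4-oxo-4H-pyran-2-yl]zinc chloride, LiCl complex (not isolated) | COc1cc(-c2oc([Zn]Cl)cc(=O)c2OCc2ccccc2)cc(OCc2ccccc2)c1OC | intermediate
12 | 5-(benzyloxy)-6-[3-(benzyloxy)-4,5-dimethoxyphenyl]-2-iodo-4H-pyran-4-one | COc1cc(-c2oc(I)cc(=O)c2OCc2ccccc2)cc(OCc2ccccc2)c1OC | intermediate
13 | 3,4-di(propan-2-yloxy)cyclobut-3-ene-1,2-dione (diisopropyl squarate) | CC(C)OC1=C(OC(C)C)C(=O)C1=O | starting material
14 | 4-hydroxy-2,3-di(propan-2-yloxy)cyclobut-2-en-1-one (racemic, one enantiomer drawn, not isolated) | CC(C)OC1=C(OC(C)C)C(=O)[C@@H]1O | intermediate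
15 | 3-(propan-2-yloxy)cyclobut-3-ene-1,2-dione (isopropyl semisquarate) | CC(C)OC1=CC(=O)C1=O | intermediate
16 | [5-(benzyloxy)-6-[3-(benzyloxy)-4,5-dimethoxyphenyl]-4-oxo-4H-pyran-2-yl]magnesium chloride, LiCl complex (not isolated) | COc1cc(-c2oc([Mg]Cl)cc(=O)c2OCc2ccccc2)cc(OCc2ccccc2)c1OC | intermediate
17 | 5-(benzyloxy)-6-[3-(benzyloxy)-4,5-dimethoxyphenyl]-2-[1-hydroxy-4-oxo-2-(propan-2-yloxy)cyclobut-2-en-1-yl]-4H-pyran-4-one (racemic, one enantiomer drawn) | CC(C)OC1=CC(=O)[C@]1(O)c1cc(=O)c(OCc2ccccc2)c(-c2cc(OC)c(OC)c(OCc3ccccc3)c2)o1 | intermediate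
18 | (3Z)-4-{5-(benzyloxy)-6-[3-(benzyloxy)-4,5-dimethoxyphenyl]-4-oxo-4H-pyran-2-yl}-4-hydroxy-3-(propan-2-yloxy)buta-1,3-dien-1-one (dienylketene, not isolated) | O=C=C/C(OC(C)C)=C(/O)c1cc(=O)c(OCc2ccccc2)c(-c2cc(OC)c(OC)c(OCc3ccccc3)c2)o1 | intermediate
19 | 3-(benzyloxy)-2-[3-(benzyloxy)-4,5-dimethoxyphenyl]-8-hydroxy-7-(propan-2-yloxy)-4aH-chromene-4,5-dione (racemic, one enantiomer drawn, not isolated) | CC(C)OC1=CC(=O)[C@H]2C(=O)C(OCc3ccccc3)=C(c3cc(OC)c(OC)c(OCc4ccccc4)c3)OC2=C1O | intermediate
20 | 3-(benzyloxy)-2-[3-(benzyloxy)-4,5-dimethoxyphenyl]-5,8-dihydroxy-7-(propan-2-yloxy)-4H-chromen-4-one | CC(C)Oc1cc(O)c2c(=O)c(OCc3ccccc3)c(-c3cc(OC)c(OC)c(OCc4ccccc4)c3)oc2c1O | intermediate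
21 | 3-(benzyloxy)-2-[3-(benzyloxy)-4,5-dimethoxyphenyl]-5-hydroxy-8-methoxy-7-(propan-2-yloxy)-4H-chromen-4-one | CC(C)Oc1cc(O)c2c(=O)c(OCc3ccccc3)c(-c3cc(OC)c(OC)c(OCc4ccccc4)c3)oc2c1OC | intermediate
22 | 3,5,7-trihydroxy-2-(3-hydroxy-4,5-dimethoxyphenyl)-8-methoxy-4H-chromen-4-one | COc1cc(-c2oc3c(OC)c(O)cc(O)c3c(=O)c2O)cc(O)c1OC | target

**Step count**
Total steps: 13. Longest linear sequence: 12 (steps 1–8 and 10–13, from aldehyde 1); step 9 is the one-step side branch to 15.

**Steps most likely to fail**

1. Step 10. Isopropylmagnesium chloride may add to the iodine-bearing carbon of 12, a vinylogous acyl iodide, and expel iodide instead of exchanging. The stabilised magnesium reagent 16 may also add to 15 slowly, or at its alkoxy-bearing carbon with loss of isopropoxide. The fallback sets out from 10 and leaves 12 aside. Deprotonation of 10 at C6 with LiTMP (lithium 2,2,6,6-tetramethylpiperidide) in THF at −78 °C should give [5-(benzyloxy)-6-[3-(benzyloxy)-4,5-dimethoxyphenyl]-4-oxo-4H-pyran-2-yl]lithium F1, the more nucleophilic lithium reagent that is the usual partner of squarate esters. Addition of 15 at −78 °C and quenching with water should bring the route back at 17.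

2. Step 11. Part of the material may open with the hydroxyl turned inward, so that the ketene is captured as a furanone. Closure onto the electron-poor pyranone double bond may be slow enough for the ketene to dimerise. The quinol may be oxidised to the quinone during isolation. The fallback sets out from 17. O-Methylation of the tertiary hydroxyl (MeI, Ag2O, MeCN, 25 °C) should give 5-(benzyloxy)-6-[3-(benzyloxy)-4,5-dimethoxyphenyl]-2-[1-methoxy-4-oxo-2-(propan-2-yloxy)cyclobut-2-en-1-yl]-4H-pyran-4-one F2 (racemic). Its thermolysis in p-xylene at 140 °C cannot lactonise, can be driven at higher temperature, and should give the air-stable 8-methyl ether directly. The route is rejoined at 21, and step 12 is no longer needed.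

3. Step 13. Benzyl cations may be transferred to the electron-rich C6 of ring A. Prolonged contact with the Lewis acid may also cleave the 4'-methyl ether, which lies between two oxygens. The fallback sets out from 21. Hydrogenolysis (H2, 10% Pd/C, EtOAc/MeOH, 25 °C) should remove both benzyl ethers without forming cations and give 3,5-dihydroxy-2-(3-hydroxy-4,5-dimethoxyphenyl)-8-methoxy-7-(propan-2-yloxy)-4H-chromen-4-one F3. A short treatment with BCl3 (CH2Cl2, −78 → 0 °C) then has only the single isopropyl ether to cleave, and the route is rejoined at 22.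

**Further compounds**
F1 | step 10 | [5-(benzyloxy)-6-[3-(benzyloxy)-4,5-dimethoxyphenyl]-4-oxo-4H-pyran-2-yl]lithium | COc1cc(-c2oc([Li])cc(=O)c2OCc2ccccc2)cc(OCc2ccccc2)c1OC
F2 | step 11 | 5-(benzyloxy)-6-[3-(benzyloxy)-4,5-dimethoxyphenyl]-2-[1-methoxy-4-oxo-2-(propan-2-yloxy)cyclobut-2-en-1-yl]-4H-pyran-4-one (racemic, one enantiomer drawn) | CC(C)OC1=CC(=O)[C@]1(OC)c1cc(=O)c(OCc2ccccc2)c(-c2cc(OC)c(OC)c(OCc3ccccc3)c2)o1
F3 | step 13 | 3,5-dihydroxy-2-(3-hydroxy-4,5-dimethoxyphenyl)-8-methoxy-7-(propan-2-yloxy)-4H-chromen-4-one | CC(C)Oc1cc(O)c2c(=O)c(O)c(-c3cc(OC)c(OC)c(O)c3)oc2c1OC
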